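| setting | dawn | noon | midnight | alder | elm | maple | larch |
|---|---|---|---|---|---|---|---|
| Z | 0.30 M | 0.30 M | 0.30 M | 0.30 M | 0.30 M (fed, over 6.0 h) | 0.30 M (fed, over 1.5 h) | 0.30 M |
| X | 0.80 equiv | 0.40 equiv | 0.60 equiv | 0.800 equiv (fed, over 6.0 h) | 0.800 equiv | 0.800 equiv | 0.800 equiv |
| D | 5 equiv | 5 equiv | 5 equiv | 5.00 equiv | 5.00 equiv | 5.00 equiv | 5.00 equiv |
| temperature | 85 °C | 100 °C | 85 °C |  | 100 °C | 100 °C | 100 °C |
| remark | run made earlier | run made earlier | run made earlier | the addition at 70 °C, then warmed to 100 °C; the feed brings no volume worth counting | all else is in the flask from the start; the feed brings no volume worth counting | all else is in the flask from the start; the feed brings no volume worth counting | everything together at the start |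
| time |  |  |  | 8.0 h | 8.0 h | 8.0 h | 8.0 h |

| run | time / h | E / % | Ez / % |
|---|---|---|---|
| dawn | 1.33 | 7 | 1 |
| dawn | 2.00 | 10 | 0 |
| dawn | 4.00 | 12 | 9 |
| dawn | 6.00 | 8 | 10 |
| dawn | 10.0 | 17 | 16 |
| dawn | 15.0 | 12 | 24 |
| noon | 0.833 | 4 | 2 |
| noon | 1.33 | 8 | 6 |
| noon | 2.00 | 8 | 8 |
| noon | 4.00 | 9 | 13 |
| noon | 6.00 | 5 | 19 |
| noon | 10.0 | 8 | 27 |
| midnight | 3.00 | 3 | 5 |
| midnight | 6.00 | 14 | 5 |
| midnight | 10.0 | 9 | 9 |
| midnight | 12.0 | 12 | 17 |
| midnight | 15.0 | 13 | 23 |
| midnight | 20.0 | 10 | 23 |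

(each reading ± 2 percentage points)

- a species is counted by the Z in it: one Ez counts as two
- on the list of suspects stand: Z + X <-> E; D + X <-> Q; Z + E -> Ez; 2 D -> J; Z <-> G

1. which flask leads in share of E in E plus Ez ("all alike" within 1.5 percentage points) (alder / elm / maple / larch / all alike)
2. share of E in E plus Ez at the end, alder
3. share of E in E plus Ez at the end, elm
4. share of E in E plus Ez at the end, maple
5. share of E in E plus Ez at the end, larch

Begin with an easy step: write the share of E, the selectivity, as one over one plus Ez/E, with both as fractions of the Z charged. The suspect Z + E gives Ez, so divide the Ez gained per hour by the E standing; how high E stands then drops out.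

In the noon run at 100 °C, Ez climbed from 8% to 27% between 2.00 h and 10.0 h, over a mean E of 7.50%. So the overtaking time, the hours in which Ez comes level with a steady E, reads 3.16 h. Noon's E already read 8% at 1.33 h, so take E as steady: the share is the overtaking time over itself plus τ, the hot hours served.

Do the cold hours count? The dawn run at 85 °C reads 8.98 h, slower than noon. The same step down again to 70 °C gives 25.6 h, longer than alder's 6.0 h of addition, and E is not steady there, since X is still coming in. So count alder's cold hours as none, and alder's τ is 2.00 h.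

Does a feed count? Ez grows with Z present. A Z feed starts from none, so count its hours at 0.5: elm has 5.00 h, maple 7.25 h, larch 8.0 h. Alder's X feed leaves Z in place.

My shares: alder 61.2%, elm 38.7%, maple 30.4%, larch 28.3%.

The forecast names alder and gives alder 57%, elm 52%, maple 30%, larch 27%, saying “Alder leads narrowly over elm, uncertainly”; its alder stands below mine and its elm above mine.

The flask gives alder 54.5%, elm 37.6%, maple 28.6%, larch 26.5%, with alder ahead.

    Z + X ⇌ E (K = 6.70 /M, k = 0.0120 /M/min, Ea = 94.0 kJ/mol, ΔH = 3.00 kJ/mol)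
    D + X ⇌ Q (K = 0.160 /M, k = 9.90 × 10⁻⁴ /M/min, Ea = 105 kJ/mol, ΔH = −50.0 kJ/mol)
    Z + E → Ez (k = 0.0230 /M/min, Ea = 96.0 kJ/mol)
    2 D → J (k = 1.40 × 10⁻⁴ /M/min, Ea = 101 kJ/mol)
    Z ⇌ G (K = 0.740, k = 0.00300 /min, Ea = 111 kJ/mol, ΔH = −24.0 kJ/mol)
    (constants at 100 °C)

Alder is not at rest at 8.00 h: it holds Z 52.5%, E 13.9%, Ez 11.6%. Left until 80.0 h, alder holds Z 6.30%, E 3.48%, Ez 85.3%, and its share falls to 3.92%, beside larch's 3.64%. The overtaking time, with alder's hot hours run on to that time, gives 4.10%.

Now take alder with 0.18 M of Z. The overtaking time stretches with the charge to 5.26 h, so the share should be 72.5%; that flask gives 66.8%.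

The readings stem from a simulated flask with made-up constants.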